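**Plan**

- Retrosynthesis: the allylic alcohol is taken back to a methyl cinnamate; ring C is opened at O1–C2; the aryl–vinyl bond at C5 is cut; C2–C3 is cut into a ring A arylacetyl enolate and a ring B benzylic bromide.
- Enabling feature: C2 is the benzylic carbon para to the free hydroxyl of ring B (the 4-hydroxy-3,5-dimethoxyphenyl ring). Oxidation of ring B therefore gives a para-quinone methide at C2, and the ring A phenol oxygen O1 adds to it to close the dihydrofuran ring C.
- Forward: the ring A acid comes from 4-bromo-2-methoxyphenol (allylation, Claisen rearrangement, alkene cleavage) and the ring B bromide from syringaldehyde. They are joined at C2–C3, the acrylate is attached at C5, both MOM groups are removed, ring C closes as the only ring-forming event, and ester reduction ends the route.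
- Stereochemistry: C3 (R) comes from alkylation of the (R)-4-benzyloxazolidin-2-one imide; C2 (S) from the trans-selective, reversible phenol addition to the methide; the E alkene from the Heck reaction.

Key step: step 14

Remark: positions are numbered as in 2,3-dihydrobenzofuran (O1, C2, C3, C3a to C7a); ring A is the benzo ring, ring B the aryl ring at C2, ring C the dihydrofuran ring; the target is the trans (2S,3R) isomer, and the acrylate is installed before ring closure so that the phenolic 2-aryl-dihydrobenzofuran is never heated with base.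

**Route**

Step 1
Reactants: 1 4-bromo-2-methoxyphenol; 2 allyl bromide (3-bromoprop-1-ene)
Product: 3 4-bromo-2-methoxy-1-(prop-2-en-1-yloxy)benzene
Conditions: K2CO3, acetone, reflux
Reagents that add atoms: none
Why: Williamson ether synthesis, in which the phenoxide formed by K2CO3 displaces bromide from the primary allylic halide and no other nucleophile is present.

Step 2
Reactants: 3 4-bromo-2-methoxy-1-(prop-2-en-1-yloxy)benzene
Product: 5 4-bromo-2-methoxy-6-(prop-2-en-1-yl)phenol, via Claisen dienone 4 (not isolated)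
Conditions: PhNEt2, 200 °C
Reagents that add atoms: none
Why: Aromatic Claisen rearrangement, whose [3,3]-sigmatropic shift delivers the allyl group to the only unsubstituted ortho carbon before dienone 4 tautomerises to the phenol, the aryl bromide being inert to heat in the absence of a metal.

Step 3
Reactants: 5 4-bromo-2-methoxy-6-(prop-2-en-1-yl)phenol
Product: 6 5-bromo-1-methoxy-2-(methoxymethoxy)-3-(prop-2-en-1-yl)benzene
Conditions: MOMCl, i-Pr2NEt, CH2Cl2, 0 °C to rt
Reagents that add atoms: chloromethyl methyl ether (MOMCl), COCCl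
Why: O-alkylation of the phenol with an α-chloro ether (MOM protection) gives an acetal that withstands the oxidants, the amide base, the hydride and the palladium/amine steps ahead and is removed by acid just before ring closure.

Step 4
Reactants: 6 5-bromo-1-methoxy-2-(methoxymethoxy)-3-(prop-2-en-1-yl)benzene
Product: 8 2-[5-bromo-3-methoxy-2-(methoxymethoxy)phenyl]acetaldehyde, via vicinal diol 7 (not isolated)
Conditions: K2OsO4·2H2O (cat.), NaIO4, 2,6-lutidine, 1,4-dioxane–H2O, rt
Reagents that add atoms: sodium periodate (NaIO4), [Na+].[O-]I(=O)(=O)=O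
Why: Lemieux–Johnson oxidation, in which catalytic dihydroxylation of the terminal alkene and periodate glycol cleavage excise the terminal CH2 while sparing the electron-rich arene, with 2,6-lutidine suppressing α-hydroxy ketone formation.

Step 5
Reactants: 8 2-[5-bromo-3-methoxy-2-(methoxymethoxy)phenyl]acetaldehyde
Product: 9 2-[5-bromo-3-methoxy-2-(methoxymethoxy)phenyl]acetic acid
Conditions: NaClO2, NaH2PO4, 2-methyl-2-butene, t-BuOH–H2O, 0 °C to rt
Reagents that add atoms: sodium chlorite (NaClO2), [Na+].[O-]Cl=O
Why: Pinnick oxidation of the crude aldehyde at a buffered pH that the aryl MOM acetal tolerates, with 2-methyl-2-butene removing hypochlorous acid before it can chlorinate the arene.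

Step 6
Reactants: 9 2-[5-bromo-3-methoxy-2-(methoxymethoxy)phenyl]acetic acid; 10 (4R)-4-benzyl-1,3-oxazolidin-2-one
Product: 12 (4R)-4-benzyl-3-{2-[5-bromo-3-methoxy-2-(methoxymethoxy)phenyl]acetyl}-1,3-oxazolidin-2-one, via mixed pivalic anhydride 11 (not isolated)
Conditions: t-BuCOCl, Et3N, THF, −20 °C; then 10, LiCl, rt
Reagents that add atoms: none
Why: N-acylation of the oxazolidinone through a mixed anhydride, in which the hindered pivaloyl carbonyl steers the LiCl-activated auxiliary to the arylacetyl carbonyl and no strong base is present to turn the acidic arylacetyl unit into a ketene.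

Step 7
Reactants: 13 syringaldehyde (4-hydroxy-3,5-dimethoxybenzaldehyde)
Product: 14 3,5-dimethoxy-4-(methoxymethoxy)benzaldehyde
Conditions: MOMCl, i-Pr2NEt, CH2Cl2, 0 °C to rt
Reagents that add atoms: chloromethyl methyl ether (MOMCl), COCCl
Why: MOM protection (O-alkylation) of the acidic, vinylogous-acid-like phenol, chosen so that both phenol protecting groups of the later coupled product fall in one acid step.

Step 8
Reactants: 14 3,5-dimethoxy-4-(methoxymethoxy)benzaldehyde
Product: 15 [3,5-dimethoxy-4-(methoxymethoxy)phenyl]methanol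
Conditions: NaBH4, MeOH, 0 °C
Reagents that add atoms: none
Why: Borohydride reduction of an aromatic aldehyde, to which the acetal and the aryl ethers are inert.

Step 9
Reactants: 15 [3,5-dimethoxy-4-(methoxymethoxy)phenyl]methanol
Product: 16 5-(bromomethyl)-1,3-dimethoxy-2-(methoxymethoxy)benzene
Conditions: CBr4, PPh3, CH2Cl2, 0 °C
Reagents that add atoms: carbon tetrabromide, BrC(Br)(Br)Br
Why: Appel reaction, which converts the benzylic alcohol to the bromide under neutral conditions that keep the MOM acetal, the reactive bromide being used without storage.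

Step 10
Reactants: 12 (4R)-4-benzyl-3-{2-[5-bromo-3-methoxy-2-(methoxymethoxy)phenyl]acetyl}-1,3-oxazolidin-2-one; 16 5-(bromomethyl)-1,3-dimethoxy-2-(methoxymethoxy)benzene
Product: 18 (4R)-4-benzyl-3-{(2R)-2-[5-bromo-3-methoxy-2-(methoxymethoxy)phenyl]-3-[3,5-dimethoxy-4-(methoxymethoxy)phenyl]propanoyl}-1,3-oxazolidin-2-one, via sodium Z-enolate 17 (not isolated)
Conditions: NaN(SiMe3)2 (1.0 equiv), THF, −78 °C; then 16, −78 to −40 °C; AcOH quench at −78 °C
Reagents that add atoms: none
Why: Evans asymmetric alkylation, in which the chelated Z-enolate 17 is shielded on the face of the C4 benzyl group of the (R)-auxiliary so that the benzylic bromide adds to the opposite face and sets the α-carbon (the future C3) as R, while the absence of excess base and the cold acidic quench guard the acidic α-aryl centre against epimerisation.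

Step 11
Reactants: 18 (4R)-4-benzyl-3-{(2R)-2-[5-bromo-3-methoxy-2-(methoxymethoxy)phenyl]-3-[3,5-dimethoxy-4-(methoxymethoxy)phenyl]propanoyl}-1,3-oxazolidin-2-one
Product: 20 (2R)-2-[5-bromo-3-methoxy-2-(methoxymethoxy)phenyl]-3-[3,5-dimethoxy-4-(methoxymethoxy)phenyl]propan-1-ol, via aldehyde 19 (not isolated)
Conditions: LiBH4, MeOH (1 equiv), THF, 0 °C
Reagents that add atoms: none
Why: Reductive cleavage of the N-acyl oxazolidinone by hydride, in which the methoxyborohydride formed in the flask attacks the exocyclic carbonyl and aldehyde 19 is reduced faster than it enolises, so the R centre is carried over unchanged and the aryl bromide and the acetals are untouched.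

Step 12
Reactants: 20 (2R)-2-[5-bromo-3-methoxy-2-(methoxymethoxy)phenyl]-3-[3,5-dimethoxy-4-(methoxymethoxy)phenyl]propan-1-ol; 21 methyl acrylate
Product: 22 methyl (2E)-3-{3-[(2R)-1-[3,5-dimethoxy-4-(methoxymethoxy)phenyl]-3-hydroxypropan-2-yl]-5-methoxy-4-(methoxymethoxy)phenyl}prop-2-enoate
Conditions: Pd(OAc)2 (cat.), P(o-tol)3, Et3N, DMF, 100 °C
Reagents that add atoms: none
Why: Mizoroki–Heck reaction, in which the aryl bromide adds oxidatively to zerovalent palladium formed from Pd(OAc)2 and the phosphine, and syn insertion of the acrylate followed by syn β-hydride elimination gives the E cinnamate with the remote stereocentre, the primary alcohol and the acetals as spectators.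

Step 13
Reactants: 22 methyl (2E)-3-{3-[(2R)-1-[3,5-dimethoxy-4-(methoxymethoxy)phenyl]-3-hydroxypropan-2-yl]-5-methoxy-4-(methoxymethoxy)phenyl}prop-2-enoate
Product: 23 methyl (2E)-3-{4-hydroxy-3-[(2R)-1-hydroxy-3-(4-hydroxy-3,5-dimethoxyphenyl)propan-2-yl]-5-methoxyphenyl}prop-2-enoate
Conditions: HCl (conc. aq., 3 equiv), MeOH, 45 °C
Reagents that add atoms: none
Why: Acid-catalysed acetal methanolysis frees both phenols at once, the methyl ester being degenerate with the solvent and the stereocentre carrying no acidic or ionisable bond.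

Step 14
Reactants: 23 methyl (2E)-3-{4-hydroxy-3-[(2R)-1-hydroxy-3-(4-hydroxy-3,5-dimethoxyphenyl)propan-2-yl]-5-methoxyphenyl}prop-2-enoate
Product: 25 methyl (2E)-3-[(2S,3R)-2-(4-hydroxy-3,5-dimethoxyphenyl)-3-(hydroxymethyl)-7-methoxy-2,3-dihydro-1-benzofuran-5-yl]prop-2-enoate, via para-quinone methide 24 (not isolated)
Conditions: DDQ (1.05 equiv), CH2Cl2–1,4-dioxane, 0 °C to rt; then CF3CO2H (cat.), rt
Reagents that add atoms: none
Why: DDQ takes a hydride equivalent (two electrons and a proton overall) from the benzylic CH2 para to the ring B hydroxyl, the most electron-rich site of 23, and gives the para-quinone methide 24, whose exocyclic carbon is the future C2. The ring A phenol oxygen then adds to that carbon in a 5-exo-trig oxa-1,6-addition that restores the aromaticity of ring B and forms O1–C2 and ring C; the closest known reaction type is the oxidation of 4-alkyl-2,6-dimethoxyphenols by DDQ or Ag2O to quinone methides that are captured by oxygen nucleophiles, the same event that closes this ring in the oxidative coupling of 4-hydroxycinnamyl phenols. The new stereocentre C2 is controlled by the C3 centre, since the aryl group takes the face anti to the hydroxymethyl group in the ring-forming transition state, and because the 4-hydroxybenzyl aryl ether reopens to the methide under the acid present (DDQH2, then CF3CO2H), any cis material should be funnelled to the more stable trans (2S,3R) isomer. The step needs oxidation of ring B and not of ring A, which is secured by the two methoxy donors and the para alkyl group of ring B, against a ring A phenol that is conjugated to an electron-poor acrylate and has no para benzylic hydrogen; ring B is symmetric, so the methide has no geometric isomers. One equivalent of oxidant at 0 °C limits further dehydrogenation of 25 to the benzofuran, and closure to the five-membered ring should outpace both the four-membered alternative through the primary hydroxyl and tautomerisation of 24 to a stilbene.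

Step 15
Reactants: 25 methyl (2E)-3-[(2S,3R)-2-(4-hydroxy-3,5-dimethoxyphenyl)-3-(hydroxymethyl)-7-methoxy-2,3-dihydro-1-benzofuran-5-yl]prop-2-enoate
Product: 27 4-[(2S,3R)-3-(hydroxymethyl)-5-[(1E)-3-hydroxyprop-1-en-1-yl]-7-methoxy-2,3-dihydro-1-benzofuran-2-yl]-2,6-dimethoxyphenol, via enal 26 (not isolated)
Conditions: i-Bu2AlH (6 equiv), THF–toluene, −78 to 0 °C; KNaC4H4O6 (aq.) work-up
Reagents that add atoms: none
Why: 1,2-Reduction of an α,β-unsaturated ester by i-Bu2AlH, in which the excess reagent first turns the phenol and the alcohol into aluminium alkoxides and then reduces the ester through enal 26 to the E allylic alcohol without touching the alkene, the benzylic aryl ether or either stereocentre.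

**Compound list**

1 | 4-bromo-2-methoxyphenol | COc1cc(Br)ccc1O | starting material
2 | allyl bromide (3-bromoprop-1-ene) | C=CCBr | starting material
3 | 4-bromo-2-methoxy-1-(prop-2-en-1-yloxy)benzene | C=CCOc1ccc(Br)cc1OC | intermediate
4 | 4-bromo-2-methoxy-6-(prop-2-en-1-yl)cyclohexa-2,4-dien-1-one (Claisen dienone, racemic, formed in the flask) | C=CCC1C=C(Br)C=C(OC)C1=O | intermediate
5 | 4-bromo-2-methoxy-6-(prop-2-en-1-yl)phenol | C=CCc1cc(Br)cc(OC)c1O | intermediate
6 | 5-bromo-1-methoxy-2-(methoxymethoxy)-3-(prop-2-en-1-yl)benzene | C=CCc1cc(Br)cc(OC)c1OCOC | intermediate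
7 | 3-[5-bromo-3-methoxy-2-(methoxymethoxy)phenyl]propane-1,2-diol (racemic, formed in the flask) | OCC(O)Cc1cc(Br)cc(OC)c1OCOC | intermediate
8 | 2-[5-bromo-3-methoxy-2-(methoxymethoxy)phenyl]acetaldehyde | O=CCc1cc(Br)cc(OC)c1OCOC | intermediate
9 | 2-[5-bromo-3-methoxy-2-(methoxymethoxy)phenyl]acetic acid | OC(=O)Cc1cc(Br)cc(OC)c1OCOC | intermediate
10 | (4R)-4-benzyl-1,3-oxazolidin-2-one | O=C1N[C@H](Cc2ccccc2)CO1 | starting material
11 | 2-[5-bromo-3-methoxy-2-(methoxymethoxy)phenyl]acetic pivalic anhydride (formed in the flask) | CC(C)(C)C(=O)OC(=O)Cc1cc(Br)cc(OC)c1OCOC | intermediate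
12 | (4R)-4-benzyl-3-{2-[5-bromo-3-methoxy-2-(methoxymethoxy)phenyl]acetyl}-1,3-oxazolidin-2-one | O=C1N(C(=O)Cc2cc(Br)cc(OC)c2OCOC)[C@H](Cc2ccccc2)CO1 | intermediate
13 | syringaldehyde (4-hydroxy-3,5-dimethoxybenzaldehyde) | COc1cc(C=O)cc(OC)c1O | starting material
14 | 3,5-dimethoxy-4-(methoxymethoxy)benzaldehyde | COCOc1c(OC)cc(C=O)cc1OC | intermediate
15 | [3,5-dimethoxy-4-(methoxymethoxy)phenyl]methanol | COCOc1c(OC)cc(CO)cc1OC | intermediate
16 | 5-(bromomethyl)-1,3-dimethoxy-2-(methoxymethoxy)benzene | COCOc1c(OC)cc(CBr)cc1OC | intermediate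
17 | sodium (1Z)-1-[(4R)-4-benzyl-2-oxo-1,3-oxazolidin-3-yl]-2-[5-bromo-3-methoxy-2-(methoxymethoxy)phenyl]ethen-1-olate (formed in the flask) | O=C1N(/C([O-])=C/c2cc(Br)cc(OC)c2OCOC)[C@H](Cc2ccccc2)CO1.[Na+] | intermediate
18 | (4R)-4-benzyl-3-{(2R)-2-[5-bromo-3-methoxy-2-(methoxymethoxy)phenyl]-3-[3,5-dimethoxy-4-(methoxymethoxy)phenyl]propanoyl}-1,3-oxazolidin-2-one | O=C1N(C(=O)[C@H](Cc2cc(OC)c(OCOC)c(OC)c2)c2cc(Br)cc(OC)c2OCOC)[C@H](Cc2ccccc2)CO1 | intermediate
19 | (2R)-2-[5-bromo-3-methoxy-2-(methoxymethoxy)phenyl]-3-[3,5-dimethoxy-4-(methoxymethoxy)phenyl]propanal (formed in the flask) | O=C[C@H](Cc1cc(OC)c(OCOC)c(OC)c1)c1cc(Br)cc(OC)c1OCOC | intermediate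
20 | (2R)-2-[5-bromo-3-methoxy-2-(methoxymethoxy)phenyl]-3-[3,5-dimethoxy-4-(methoxymethoxy)phenyl]propan-1-ol | OC[C@H](Cc1cc(OC)c(OCOC)c(OC)c1)c1cc(Br)cc(OC)c1OCOC | intermediate
21 | methyl acrylate | C=CC(=O)OC | starting material
22 | methyl (2E)-3-{3-[(2R)-1-[3,5-dimethoxy-4-(methoxymethoxy)phenyl]-3-hydroxypropan-2-yl]-5-methoxy-4-(methoxymethoxy)phenyl}prop-2-enoate | OC[C@H](Cc1cc(OC)c(OCOC)c(OC)c1)c1cc(/C=C/C(=O)OC)cc(OC)c1OCOC | intermediate
23 | methyl (2E)-3-{4-hydroxy-3-[(2R)-1-hydroxy-3-(4-hydroxy-3,5-dimethoxyphenyl)propan-2-yl]-5-methoxyphenyl}prop-2-enoate | OC[C@H](Cc1cc(OC)c(O)c(OC)c1)c1cc(/C=C/C(=O)OC)cc(OC)c1O | intermediate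
24 | methyl (2E)-3-{3-[(2R)-1-(3,5-dimethoxy-4-oxocyclohexa-2,5-dien-1-ylidene)-3-hydroxypropan-2-yl]-4-hydroxy-5-methoxyphenyl}prop-2-enoate (para-quinone methide, formed in the flask) | OC[C@H](C=C1C=C(OC)C(=O)C(OC)=C1)c1cc(/C=C/C(=O)OC)cc(OC)c1O | intermediate
25 | methyl (2E)-3-[(2S,3R)-2-(4-hydroxy-3,5-dimethoxyphenyl)-3-(hydroxymethyl)-7-methoxy-2,3-dihydro-1-benzofuran-5-yl]prop-2-enoate | COc1cc([C@H]2Oc3c(OC)cc(/C=C/C(=O)OC)cc3[C@@H]2CO)cc(OC)c1O | intermediate
26 | (2E)-3-[(2S,3R)-2-(4-hydroxy-3,5-dimethoxyphenyl)-3-(hydroxymethyl)-7-methoxy-2,3-dihydro-1-benzofuran-5-yl]prop-2-enal (formed in the flask) | COc1cc([C@H]2Oc3c(OC)cc(/C=C/C=O)cc3[C@@H]2CO)cc(OC)c1O | intermediate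
27 | 4-[(2S,3R)-3-(hydroxymethyl)-5-[(1E)-3-hydroxyprop-1-en-1-yl]-7-methoxy-2,3-dihydro-1-benzofuran-2-yl]-2,6-dimethoxyphenol | COc1cc([C@H]2Oc3c(OC)cc(/C=C/CO)cc3[C@@H]2CO)cc(OC)c1O | target

**Step count**

Total steps: 15. Longest linear sequence: 12 steps (steps 1 to 6 and 10 to 15, from 4-bromo-2-methoxyphenol); steps 7 to 9 make the ring B bromide in a separate branch.

**Steps most likely to fail**

Step 14 (oxidative ring closure). Three processes are at risk: tautomerisation of methide 24 to a stilbene before O1 adds, which would destroy the C3 centre; further dehydrogenation of 25 towards the benzofuran by unreacted oxidant; and incomplete funnelling to the trans isomer. The fallback separates oxidation from ring closure. Setting out from 23, DDQ (1.0 equiv) in MeOH at 0 °C lets the solvent capture the methide as fast as it forms and should give methyl (2E)-3-{4-hydroxy-3-[(2R)-1-hydroxy-3-(4-hydroxy-3,5-dimethoxyphenyl)-3-methoxypropan-2-yl]-5-methoxyphenyl}prop-2-enoate F1 as a mixture of epimers at the methoxy-bearing carbon. After removal of the hydroquinone, CF3CO2H (cat.) in CH2Cl2 ionises this 4-hydroxybenzyl methyl ether with loss of methanol, and the ring A phenol closes ring C under thermodynamic control, which comes back to the route at 25.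

Step 10 (enolate alkylation). The processes at risk are epimerisation of the doubly activated α-aryl centre by base or on work-up, and ionisation of the electron-rich benzylic bromide before it is alkylated. The fallback forms C2–C3 by condensation and sets C3 by catalytic hydrogenation. Setting out from acid 9 and aldehyde 14, a Perkin condensation (Ac2O, Et3N, 110 °C) should give (2E)-2-[5-bromo-3-methoxy-2-(methoxymethoxy)phenyl]-3-[3,5-dimethoxy-4-(methoxymethoxy)phenyl]prop-2-enoic acid F2. Asymmetric hydrogenation of this α-aryl cinnamic acid (H2, Ru(OAc)2(BINAP), MeOH) should then give (2R)-2-[5-bromo-3-methoxy-2-(methoxymethoxy)phenyl]-3-[3,5-dimethoxy-4-(methoxymethoxy)phenyl]propanoic acid F3. The BINAP antipode that leads to the R acid would have to be fixed by a test reduction, and the enantiomeric purity can be raised by crystallising an amine salt. Reduction of the acid with BH3·SMe2 in THF comes back to the route at 20.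

Step 12 (Heck coupling). The processes at risk are slow oxidative addition of the electron-rich aryl bromide with loss of the catalyst as palladium black at 100 °C, and conjugate addition of the primary alcohol to the acrylate. The fallback builds the alkene by carbonyl olefination. Setting out from 20, n-BuLi (2.2 equiv, THF, −78 °C) deprotonates the alcohol and exchanges bromine for lithium to give the aryllithium alkoxide F4. DMF formylates it to 3-[(2R)-1-[3,5-dimethoxy-4-(methoxymethoxy)phenyl]-3-hydroxypropan-2-yl]-5-methoxy-4-(methoxymethoxy)benzaldehyde F5. A Wittig reaction with the stabilised ylide Ph3P=CHCO2Me (toluene, 80 °C) is E-selective and comes back to the route at 22.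

**Further compounds**

F1 | step 14 | methyl (2E)-3-{4-hydroxy-3-[(2R)-1-hydroxy-3-(4-hydroxy-3,5-dimethoxyphenyl)-3-methoxypropan-2-yl]-5-methoxyphenyl}prop-2-enoate (epimers at C3 of the propyl chain) | OC[C@H](C(OC)c1cc(OC)c(O)c(OC)c1)c1cc(/C=C/C(=O)OC)cc(OC)c1O
F2 | step 10 | (2E)-2-[5-bromo-3-methoxy-2-(methoxymethoxy)phenyl]-3-[3,5-dimethoxy-4-(methoxymethoxy)phenyl]prop-2-enoic acid | OC(=O)/C(=C/c1cc(OC)c(OCOC)c(OC)c1)c1cc(Br)cc(OC)c1OCOC
F3 | step 10 | (2R)-2-[5-bromo-3-methoxy-2-(methoxymethoxy)phenyl]-3-[3,5-dimethoxy-4-(methoxymethoxy)phenyl]propanoic acid | OC(=O)[C@H](Cc1cc(OC)c(OCOC)c(OC)c1)c1cc(Br)cc(OC)c1OCOC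
F4 | step 12 | lithium (2R)-3-[3,5-dimethoxy-4-(methoxymethoxy)phenyl]-2-[5-lithio-3-methoxy-2-(methoxymethoxy)phenyl]propan-1-olate | [Li+].[O-]C[C@H](Cc1cc(OC)c(OCOC)c(OC)c1)c1cc([Li])cc(OC)c1OCOC
F5 | step 12 | 3-[(2R)-1-[3,5-dimethoxy-4-(methoxymethoxy)phenyl]-3-hydroxypropan-2-yl]-5-methoxy-4-(methoxymethoxy)benzaldehyde | OC[C@H](Cc1cc(OC)c(OCOC)c(OC)c1)c1cc(C=O)cc(OC)c1OCOC
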